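**Plan**

- Retrosynthetic cuts: the 3'–8'' biaryl bond (Suzuki–Miyaura) separates a flavone unit, taken from apigenin, from the flavanone unit. In the flavanone, ring C is cut at C-3–C-4 and at O-1–C-8a.
- Enabling feature: in ring C the ketone carbon C-4 and the ether oxygen O-1 sit on neighbouring ring A carbons (C-4a, C-8a), and O-1–C-2(H)(aryl)–C-3H2 is a terminal aryl oxirane opened at its CH2. C-4 is therefore used with reversed polarity as a 1,3-dithiane anion, and C-8a as an aryl fluoride.
- Forward order: ring A fluoro-dithiane (2 steps) and (R)-aryl oxirane (3 steps); a one-pot epoxide opening/oxido-SNAr closes ring C as its 4,4-dithioketal; borylation; Suzuki union with 8-iodo-tri-O-benzylapigenin; dithiane hydrolysis; hydrogenolysis.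
- Stereochemistry: C-2 is the only stereocentre. It is set by the CBS reduction in step 5 and carried through the ring closure without any bond to it being broken.
- Protection logic: the dithioketal removes the C-4 carbonyl, so base-induced ring opening to a chalcone cannot racemise C-2 until after the last basic step. The 7-OMe comes from the starting aldehyde; all other phenols travel as benzyl ethers.

Key step: step 6

Assumption: rotation about the 3'–8'' biaryl axis is taken to be fast at room temperature (the target is drawn without axial chirality), so C-2 is the only stereogenic element to control.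

**Route**

Step 1
Reactants: 1 2,6-difluoro-4-methoxybenzaldehyde
Product: 2 2-(benzyloxy)-6-fluoro-4-methoxybenzaldehyde
Conditions: BnOH (1.0 equiv), K2CO3, DMF, 60 °C
Reagents that add atoms: benzyl alcohol, OCc1ccccc1
Why: SNAr of benzyl oxide at a fluorine ortho to the formyl group; the two fluorines are equivalent and the first alkoxy group deactivates the ring, so mono-substitution should result.

Step 2
Reactants: 2 2-(benzyloxy)-6-fluoro-4-methoxybenzaldehyde
Product: 3 2-[2-(benzyloxy)-6-fluoro-4-methoxyphenyl]-1,3-dithiane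
Conditions: HS(CH2)3SH, BF3·OEt2 (0.2 equiv), CH2Cl2, 0 °C
Reagents that add atoms: propane-1,3-dithiol, SCCCS
Why: Lewis-acid dithioacetalisation of the aldehyde gives the Corey–Seebach acyl-anion precursor; brief exposure at 0 °C should leave the benzyl ether intact.

Step 3
Reactants: 4 1-(3-bromo-4-hydroxyphenyl)ethanone
Product: 5 1-[4-(benzyloxy)-3-bromophenyl]ethanone
Conditions: BnBr, K2CO3, acetone, reflux
Reagents that add atoms: benzyl bromide, BrCc1ccccc1
Why: Williamson etherification of an acidic para-acyl phenol.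

Step 4
Reactants: 5 1-[4-(benzyloxy)-3-bromophenyl]ethanone
Product: 6 1-[4-(benzyloxy)-3-bromophenyl]-2-bromoethanone
Conditions: CuBr2 (2 equiv), EtOAc/CHCl3, reflux
Reagents that add atoms: CuBr2, Br[Cu]Br
Why: alpha-bromination of an aryl methyl ketone through its enol with CuBr2, which should stop at the monobromide and leave the deactivated ring untouched.

Step 5
Reactants: 6 1-[4-(benzyloxy)-3-bromophenyl]-2-bromoethanone
Product: 8 (R)-2-[4-(benzyloxy)-3-bromophenyl]oxirane, via (R)-bromohydrin 7 (not isolated)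
Conditions: (R)-2-methyl-CBS-oxazaborolidine (0.1 equiv), BH3·SMe2, THF, 0 °C; MeOH; then 2 M NaOH, rt
Reagents that add atoms: none
Why: Corey–Bakshi–Shibata reduction under catalyst control (aryl as the large group, so the (R)-catalyst should give the (R)-bromohydrin), then intramolecular Williamson closure at the CH2Br carbon, which does not touch the stereocentre.

Step 6
Reactants: 3 2-[2-(benzyloxy)-6-fluoro-4-methoxyphenyl]-1,3-dithiane; 8 (R)-2-[4-(benzyloxy)-3-bromophenyl]oxirane
Product: 11 (2S)-5-(benzyloxy)-2-[4-(benzyloxy)-3-bromophenyl]-7-methoxyspiro[chromane-4,2'-[1,3]dithiane], via lithiated dithiane 9 (not isolated), via lithium alkoxide 10 (not isolated)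
Conditions: 3 (1.1 equiv), n-BuLi (1.05 equiv), THF, −78 to −30 °C; 8 (1.0 equiv), DMPU, −78 to 0 °C; then KOtBu (1.1 equiv), 50 °C
Reagents that add atoms: none
Why: Deprotonation of 3 at the dithiane carbon gives acyl-anion equivalent 9 (polarity reversal of the C-4 carbonyl carbon), which opens oxirane 8 by SN2 attack at its unsubstituted CH2 to form the C-3–C-4 bond and release the C-2 alkoxide 10; after cation exchange to potassium the alkoxide adds to the fluorine-bearing ring carbon C-8a and expels fluoride through a Meisenheimer adduct, forming the O-1–C-8a bond. The closest known reaction types are the Corey–Seebach alkylation of 2-lithio-1,3-dithianes by terminal epoxides and the alkoxide SNAr cyclisation of 3-(2-fluoroaryl)propanols to chromans. Ring C closes by a 6-exo-trig addition–elimination at an aromatic carbon. No stereocentre is created: C-2 is the oxirane carbon of 8 and none of its bonds is broken, so (R)-8 should give (2S)-11 with retention, the descriptor changing only because the ranking of aryl and CH2 inverts. The selectivities needed are terminal rather than benzylic opening of the electron-rich styrene oxide (secured by the bulky tertiary carbanion and Lewis-acid-free, DMPU-solvated conditions), dithiane C–H rather than aryl C–H lithiation (kinetically favoured at −78 °C, with 3 in slight excess so that no free n-BuLi meets the aryl bromide), and displacement of fluoride only (bromide and alkoxy groups are not SNAr leaving groups here). The dithiane holds C-4 at the ketone oxidation level without a carbonyl, so retro-aldol cleavage, dehydration to a chalcone and base-induced ring opening cannot occur in this step or in the two basic steps that follow.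

Step 7
Reactants: 11 (2S)-5-(benzyloxy)-2-[4-(benzyloxy)-3-bromophenyl]-7-methoxyspiro[chromane-4,2'-[1,3]dithiane]
Product: 12 (2S)-5-(benzyloxy)-2-[4-(benzyloxy)-3-(4,4,5,5-tetramethyl-1,3,2-dioxaborolan-2-yl)phenyl]-7-methoxyspiro[chromane-4,2'-[1,3]dithiane]
Conditions: B2pin2, Pd(dppf)Cl2 (5 mol%), KOAc, 1,4-dioxane, 90 °C
Reagents that add atoms: bis(pinacolato)diboron, CC1(C)OB(OC1(C)C)B1OC(C)(C)C(C)(C)O1
Why: Miyaura borylation of an aryl bromide; the weak acetate base and the absence of a carbonyl leave C-2 untouched, and thioacetals are normally tolerated by this catalyst.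

Step 8
Reactants: 13 apigenin (5,7-dihydroxy-2-(4-hydroxyphenyl)-4H-chromen-4-one)
Product: 14 5,7-bis(benzyloxy)-2-[4-(benzyloxy)phenyl]-4H-chromen-4-one
Conditions: BnBr (4 equiv), K2CO3, DMF, 80 °C
Reagents that add atoms: benzyl bromide, BrCc1ccccc1
Why: Williamson etherification of all three phenols; excess reagent and heat are used because the chelated 5-OH reacts last.

Step 9
Reactants: 14 5,7-bis(benzyloxy)-2-[4-(benzyloxy)phenyl]-4H-chromen-4-one
Product: 15 5,7-bis(benzyloxy)-2-[4-(benzyloxy)phenyl]-8-iodo-4H-chromen-4-one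
Conditions: NIS (1.1 equiv), CF3CO2H (cat.), CH2Cl2, 0 °C to rt
Reagents that add atoms: N-iodosuccinimide, O=C1CCC(=O)N1I
Why: electrophilic aromatic iodination of the phloroglucinol-type ring; with the 5-oxygen alkylated, 5,7-dialkoxyflavones are attacked at C-8, and C-6 is further shielded by two flanking benzyloxy groups.

Step 10
Reactants: 12 (2S)-5-(benzyloxy)-2-[4-(benzyloxy)-3-(4,4,5,5-tetramethyl-1,3,2-dioxaborolan-2-yl)phenyl]-7-methoxyspiro[chromane-4,2'-[1,3]dithiane]; 15 5,7-bis(benzyloxy)-2-[4-(benzyloxy)phenyl]-8-iodo-4H-chromen-4-one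
Product: 16 5,7-bis(benzyloxy)-8-{2-(benzyloxy)-5-[(2S)-5-(benzyloxy)-7-methoxyspiro[chromane-4,2'-[1,3]dithian]-2-yl]phenyl}-2-[4-(benzyloxy)phenyl]-4H-chromen-4-one
Conditions: Pd(OAc)2 (5 mol%), SPhos (10 mol%), K3PO4, toluene/H2O, 90 °C
Reagents that add atoms: none
Why: Suzuki–Miyaura coupling of a flavone 8-iodide with a B-ring boronate, the established way to the 3'–8'' biflavone bond; a dialkylbiarylphosphine is chosen for the tri-ortho-substituted biaryl, and the aqueous base cannot racemise C-2 because C-4 is still a dithioketal.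

Step 11
Reactants: 16 5,7-bis(benzyloxy)-8-{2-(benzyloxy)-5-[(2S)-5-(benzyloxy)-7-methoxyspiro[chromane-4,2'-[1,3]dithian]-2-yl]phenyl}-2-[4-(benzyloxy)phenyl]-4H-chromen-4-one
Product: 17 5,7-bis(benzyloxy)-8-{2-(benzyloxy)-5-[(2S)-5-(benzyloxy)-7-methoxy-4-oxochroman-2-yl]phenyl}-2-[4-(benzyloxy)phenyl]-4H-chromen-4-one
Conditions: MeI (excess), CaCO3, MeCN/H2O (9:1), 45 °C
Reagents that add atoms: water, O
Why: alkylative dithiane hydrolysis (S-methylation, ionisation to a thionium ion stabilised by the electron-rich ring A, capture by water); it is non-oxidative and buffered near neutrality, so the fully O-protected flavanone should not open to a chalcone.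

Step 12
Reactants: 17 5,7-bis(benzyloxy)-8-{2-(benzyloxy)-5-[(2S)-5-(benzyloxy)-7-methoxy-4-oxochroman-2-yl]phenyl}-2-[4-(benzyloxy)phenyl]-4H-chromen-4-one
Product: 18 8-{2-hydroxy-5-[(2S)-5-hydroxy-7-methoxy-4-oxochroman-2-yl]phenyl}-5,7-dihydroxy-2-(4-hydroxyphenyl)-4H-chromen-4-one (CNP0107492.1)
Conditions: H2 (1 atm), 10% Pd/C, EtOAc/MeOH, rt, stopped at full debenzylation; base-free work-up
Reagents that add atoms: none
Why: hydrogenolysis of the five benzyl aryl ethers under neutral conditions leaves the methyl ether, the flavone and the configuration at C-2 (no base, hence no retro-oxa-Michael opening) unchanged.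

**Compound list**

1 | 2,6-difluoro-4-methoxybenzaldehyde | COc1cc(F)c(C=O)c(F)c1 | starting material
2 | 2-(benzyloxy)-6-fluoro-4-methoxybenzaldehyde | COc1cc(F)c(C=O)c(OCc2ccccc2)c1 | intermediate
3 | 2-[2-(benzyloxy)-6-fluoro-4-methoxyphenyl]-1,3-dithiane | COc1cc(F)c(C2SCCCS2)c(OCc3ccccc3)c1 | intermediate
4 | 1-(3-bromo-4-hydroxyphenyl)ethanone | CC(=O)c1ccc(O)c(Br)c1 | starting material
5 | 1-[4-(benzyloxy)-3-bromophenyl]ethanone | CC(=O)c1ccc(OCc2ccccc2)c(Br)c1 | intermediate
6 | 1-[4-(benzyloxy)-3-bromophenyl]-2-bromoethanone | BrCC(=O)c1ccc(OCc2ccccc2)c(Br)c1 | intermediate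
7 | (R)-1-[4-(benzyloxy)-3-bromophenyl]-2-bromoethanol ((R)-bromohydrin) | BrC[C@H](O)c1ccc(OCc2ccccc2)c(Br)c1 | intermediate
8 | (R)-2-[4-(benzyloxy)-3-bromophenyl]oxirane | Brc1cc(ccc1OCc2ccccc2)[C@@H]3CO3 | intermediate
9 | 2-[2-(benzyloxy)-6-fluoro-4-methoxyphenyl]-2-lithio-1,3-dithiane (lithiated dithiane) | COc1cc(F)c(C2([Li])SCCCS2)c(OCc3ccccc3)c1 | intermediate
10 | lithium (1S)-1-[4-(benzyloxy)-3-bromophenyl]-2-{2-[2-(benzyloxy)-6-fluoro-4-methoxyphenyl]-1,3-dithian-2-yl}ethanolate (lithium alkoxide) | COc1cc(F)c(c(OCc2ccccc2)c1)C3(SCCCS3)C[C@H]([O-])c4ccc(OCc5ccccc5)c(Br)c4.[Li+] | intermediate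
11 | (2S)-5-(benzyloxy)-2-[4-(benzyloxy)-3-bromophenyl]-7-methoxyspiro[chromane-4,2'-[1,3]dithiane] | COc1cc(OCc2ccccc2)c3c(c1)O[C@H](c4ccc(OCc5ccccc5)c(Br)c4)CC36SCCCS6 | intermediate
12 | (2S)-5-(benzyloxy)-2-[4-(benzyloxy)-3-(4,4,5,5-tetramethyl-1,3,2-dioxaborolan-2-yl)phenyl]-7-methoxyspiro[chromane-4,2'-[1,3]dithiane] | COc1cc(OCc2ccccc2)c3c(c1)O[C@H](c4ccc(OCc5ccccc5)c(B7OC(C)(C)C(C)(C)O7)c4)CC36SCCCS6 | intermediate
13 | apigenin (5,7-dihydroxy-2-(4-hydroxyphenyl)-4H-chromen-4-one) | O=c1cc(-c2ccc(O)cc2)oc2cc(O)cc(O)c12 | starting material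
14 | 5,7-bis(benzyloxy)-2-[4-(benzyloxy)phenyl]-4H-chromen-4-one | O=c1cc(-c2ccc(OCc3ccccc3)cc2)oc2cc(OCc3ccccc3)cc(OCc3ccccc3)c12 | intermediate
15 | 5,7-bis(benzyloxy)-2-[4-(benzyloxy)phenyl]-8-iodo-4H-chromen-4-one | O=c1cc(-c2ccc(OCc3ccccc3)cc2)oc2c(I)c(OCc3ccccc3)cc(OCc3ccccc3)c12 | intermediate
16 | 5,7-bis(benzyloxy)-8-{2-(benzyloxy)-5-[(2S)-5-(benzyloxy)-7-methoxyspiro[chromane-4,2'-[1,3]dithian]-2-yl]phenyl}-2-[4-(benzyloxy)phenyl]-4H-chromen-4-one | COc1cc(OCc2ccccc2)c2c(c1)O[C@H](c1ccc(OCc3ccccc3)c(-c3c(OCc4ccccc4)cc(OCc4ccccc4)c4c(=O)cc(-c5ccc(OCc6ccccc6)cc5)oc34)c1)CC21SCCCS1 | intermediate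
17 | 5,7-bis(benzyloxy)-8-{2-(benzyloxy)-5-[(2S)-5-(benzyloxy)-7-methoxy-4-oxochroman-2-yl]phenyl}-2-[4-(benzyloxy)phenyl]-4H-chromen-4-one | COc1cc(OCc2ccccc2)c2c(c1)O[C@H](c1ccc(OCc3ccccc3)c(-c3c(OCc4ccccc4)cc(OCc4ccccc4)c4c(=O)cc(-c5ccc(OCc6ccccc6)cc5)oc34)c1)CC2=O | intermediate
18 | 8-{2-hydroxy-5-[(2S)-5-hydroxy-7-methoxy-4-oxochroman-2-yl]phenyl}-5,7-dihydroxy-2-(4-hydroxyphenyl)-4H-chromen-4-one (CNP0107492.1) | COc1cc(O)c2c(c1)O[C@H](c1ccc(O)c(-c3c(O)cc(O)c4c(=O)cc(-c5ccc(O)cc5)oc34)c1)CC2=O | target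

**Count**

Total steps: 12. Longest linear sequence: 8 steps (4 → 5 → 6 → 8 → 11 → 12 → 16 → 17 → 18).

**Steps most likely to fail**

1. Step 6. The alkoxide may close too slowly onto the non-activated, alkoxy-substituted fluoroarene. At the temperature then needed, base could attack the aryl bromide (dehydrohalogenation) or aryl C–H metalation could compete with dithiane metalation. The fallback keeps the dithiane/epoxide union but forms ring C at O-1–C-2 by a Mitsunobu etherification with inversion; it sets out from aldehyde 2 and bromoketone 6 and returns at 11. Aldehyde 2 is treated with 2-(methylsulfonyl)ethanol and NaH in DMF; SNAr gives 2-(benzyloxy)-4-methoxy-6-[2-(methylsulfonyl)ethoxy]benzaldehyde F1, which is not isolated and loses methyl vinyl sulfone to give 2-(benzyloxy)-6-hydroxy-4-methoxybenzaldehyde F2. Dithioacetalisation as in step 2 gives 3-(benzyloxy)-2-(1,3-dithian-2-yl)-5-methoxyphenol F3. Bromoketone 6 is reduced with the (S)-configured CBS catalyst to (S)-1-[4-(benzyloxy)-3-bromophenyl]-2-bromoethanol F4 and closed with NaOH to (S)-2-[4-(benzyloxy)-3-bromophenyl]oxirane F5. Double deprotonation of F3 with n-BuLi (2.2 equiv) gives the O,C-dilithio derivative of 3-(benzyloxy)-2-(1,3-dithian-2-yl)-5-methoxyphenol F6, which opens F5 at CH2 to give 3-(benzyloxy)-2-{2-[(2R)-2-[4-(benzyloxy)-3-bromophenyl]-2-hydroxyethyl]-1,3-dithian-2-yl}-5-methoxyphenol F7. Mitsunobu cyclisation (PPh3, DIAD, THF, 0 °C) with inversion at the carbinol carbon should give (2S)-11.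

2. Step 10. Transmetalation and reductive elimination at the doubly flanked C-8 iodide may be slow, so that protodeboronation and deiodination take over, and the dithioketal sulfur may inhibit the catalyst. The fallback unmasks the ketone first and joins the halves under neutral Stille conditions; it sets out from 11 and 15 and returns at 17. Bromide 11 is hydrolysed as in step 11 to (2S)-5-(benzyloxy)-2-[4-(benzyloxy)-3-bromophenyl]-7-methoxychroman-4-one F8. Stannylation (Me3SnSnMe3, Pd(PPh3)4, toluene, 100 °C) gives (2S)-5-(benzyloxy)-2-[4-(benzyloxy)-3-(trimethylstannyl)phenyl]-7-methoxychroman-4-one F9. Base-free Stille coupling of F9 with 15 (Pd2(dba)3, AsPh3, CuI, NMP, 70 °C) should give 17 without exposing the flavanone to base.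

3. Step 12. The hydrogenation may run on (saturation of the flavone C-2''=C-3'' bond, hydrogenolytic opening of the benzylic C-2–O-1 bond) or stall through poisoning of the catalyst by sulfur residues. The fallback is a non-reductive Lewis-acid debenzylation with a cation scavenger (BCl3, pentamethylbenzene, CH2Cl2, −78 °C, methanol quench). It sets out from 17 and returns at 18 with no new intermediate; the 7-methyl ether, which is not peri to a carbonyl, should survive at this temperature.

**Further compounds**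

F1 | step 6 | 2-(benzyloxy)-4-methoxy-6-[2-(methylsulfonyl)ethoxy]benzaldehyde | COc1cc(OCCS(C)(=O)=O)c(C=O)c(OCc2ccccc2)c1
F2 | step 6 | 2-(benzyloxy)-6-hydroxy-4-methoxybenzaldehyde | COc1cc(O)c(C=O)c(OCc2ccccc2)c1
F3 | step 6 | 3-(benzyloxy)-2-(1,3-dithian-2-yl)-5-methoxyphenol | COc1cc(O)c(C2SCCCS2)c(OCc3ccccc3)c1
F4 | step 6 | (S)-1-[4-(benzyloxy)-3-bromophenyl]-2-bromoethanol | BrC[C@@H](O)c1ccc(OCc2ccccc2)c(Br)c1
F5 | step 6 | (S)-2-[4-(benzyloxy)-3-bromophenyl]oxirane | Brc1cc(ccc1OCc2ccccc2)[C@H]3CO3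
F6 | step 6 | O,C-dilithio derivative of 3-(benzyloxy)-2-(1,3-dithian-2-yl)-5-methoxyphenol | COc1cc(O[Li])c(C2([Li])SCCCS2)c(OCc3ccccc3)c1
F7 | step 6 | 3-(benzyloxy)-2-{2-[(2R)-2-[4-(benzyloxy)-3-bromophenyl]-2-hydroxyethyl]-1,3-dithian-2-yl}-5-methoxyphenol | COc1cc(O)c(c(OCc2ccccc2)c1)C3(SCCCS3)C[C@@H](O)c4ccc(OCc5ccccc5)c(Br)c4
F8 | step 10 | (2S)-5-(benzyloxy)-2-[4-(benzyloxy)-3-bromophenyl]-7-methoxychroman-4-one | COc1cc(OCc2ccccc2)c3c(c1)O[C@H](c4ccc(OCc5ccccc5)c(Br)c4)CC3=O
F9 | step 10 | (2S)-5-(benzyloxy)-2-[4-(benzyloxy)-3-(trimethylstannyl)phenyl]-7-methoxychroman-4-one | COc1cc(OCc2ccccc2)c3c(c1)O[C@H](c4ccc(OCc5ccccc5)c([Sn](C)(C)C)c4)CC3=O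
F0 | step 12 | none | none
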